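**Retrosynthetic overview**

1. The target is a trans-2,3-dibenzyl-γ-butyrolactone (ring O1–C1(=O)–C2–C3–C4, benzylic carbons C7' on C2 and C7'' on C3). The strategy rests on C4 being a lone oxymethylene carbon on C3: while C7'' is carried as an aryl ketone, C3–H is the one readily enolised C–H of the skeleton.
2. Last operation: C7''=O is reduced to CH2 in the β-aroyl lactone.
3. Key disconnection: C3–C4 (aldol addition to formaldehyde) and C1–O1 (lactonisation) from an (R)-γ-keto acid. The γ-lactone is the only ring formed, and C3 is then equilibrated trans to C2.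
4. The keto acid comes from C2–C3 bond formation: an N-(3-arylpropanoyl)oxazolidinone enolate is alkylated with the α-bromo aryl ketone, and the auxiliary sets C2.

Key step: step 5

Remark: in the furanone names C2 is position 3 and C3 is position 4; commercial 37% aqueous formaldehyde is assumed as the formaldehyde source.

**Step 1**
Reactants: 1 3-(3,4,5-trimethoxyphenyl)propanoic acid; 2 (S)-4-benzyl-2-oxazolidinone
Product: 4 (S)-4-benzyl-3-[3-(3,4,5-trimethoxyphenyl)propanoyl]oxazolidin-2-one, via mixed pivalic anhydride 3 (not isolated)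
Conditions: PivCl, Et3N, THF, −20 °C; then LiCl, 2, −20 °C to rt
Reagents that add atoms: none
Why: Mixed-anhydride N-acylation of the oxazolidinone promoted by LiCl and Et3N is a standard way to load the auxiliary; no stereocentre is formed and the auxiliary centre is not touched.

**Step 2**
Reactants: 5 3',4',5'-trimethoxyacetophenone
Product: 6 2-bromo-1-(3,4,5-trimethoxyphenyl)ethan-1-one
Conditions: CuBr2 (2 equiv), EtOAc/CHCl3, reflux
Reagents that add atoms: CuBr2, Br[Cu]Br
Why: α-Bromination of an aryl methyl ketone with CuBr2 proceeds through the enol and should spare the electron-rich ring, which free Br2 could brominate.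

**Step 3**
Reactants: 4 (S)-4-benzyl-3-[3-(3,4,5-trimethoxyphenyl)propanoyl]oxazolidin-2-one; 6 2-bromo-1-(3,4,5-trimethoxyphenyl)ethan-1-one
Product: 8 (S)-4-benzyl-3-[(R)-2-(3,4,5-trimethoxybenzyl)-4-oxo-4-(3,4,5-trimethoxyphenyl)butanoyl]oxazolidin-2-one, via sodium (Z)-enolate 7 (not isolated)
Conditions: NaN(SiMe3)2, THF, −78 °C; then 6, −78 to −40 °C
Reagents that add atoms: none
Why: Evans asymmetric alkylation: the chelated sodium (Z)-enolate 7 should be attacked by the activated α-bromoketone on the face opposite the benzyl group of the auxiliary, which sets C2 as R.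

**Step 4**
Reactants: 8 (S)-4-benzyl-3-[(R)-2-(3,4,5-trimethoxybenzyl)-4-oxo-4-(3,4,5-trimethoxyphenyl)butanoyl]oxazolidin-2-one
Product: 10 (R)-2-(3,4,5-trimethoxybenzyl)-4-oxo-4-(3,4,5-trimethoxyphenyl)butanoic acid, via peroxy acid 9 (not isolated)
Conditions: LiOH, H2O2, THF/H2O, 0 °C; then aq. Na2SO3; then HCl to pH 2
Reagents that add atoms: hydrogen peroxide, OO
Why: Hydroperoxide cleavage of an Evans imide: the hydroperoxide anion attacks the exocyclic carbonyl selectively, sulfite reduces the peroxy acid 9, and C2 is not enolised under these conditions, so its configuration should be kept.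

**Step 5**
Reactants: 10 (R)-2-(3,4,5-trimethoxybenzyl)-4-oxo-4-(3,4,5-trimethoxyphenyl)butanoic acid; 11 formaldehyde
Product: 14 (3R,4R)-3-(3,4,5-trimethoxybenzyl)-4-(3,4,5-trimethoxybenzoyl)dihydrofuran-2(3H)-one, via hydroxy acid 12 (not isolated), via lactone epimer mixture 13 (not isolated)
Conditions: 37% aq. CH2O (1.1 equiv), NaOH (1.3 equiv), H2O/THF, 0 °C to rt; then 2 M HCl to pH 1, 40 °C; extract, then DBU (0.2 equiv), CH2Cl2, rt
Reagents that add atoms: none
Why: In aqueous NaOH the acid is held as its carboxylate, so C2–H is not removed and only the C3 methylene next to the aryl ketone enolises; this enolate adds to formaldehyde (crossed aldol hydroxymethylation, the classical formaldehyde condensation of 3-aroylpropionic acids) to form C3–C4 and give hydroxy acid 12 as a mixture of C3 epimers. On acidification the primary C4 hydroxyl attacks the C1 carboxyl in a 5-exo-trig acyl substitution, which closes the γ-lactone through C1–O1 for both epimers and gives 13. In 13 the C3–H is α to the aryl ketone and far more acidic than the C2–H α to the lactone carbonyl, so catalytic DBU should epimerise C3 alone, and the equilibrium should favour the trans isomer 14, in which the aroyl group lies opposite the C2 benzyl group fixed by the auxiliary; the new C3 centre is thus set under thermodynamic control relayed from C2. Mono-addition is secured by using close to one equivalent of formaldehyde and by the slower second aldol at the now tertiary C3. Ring opening of the lactone by E1cB loss of the C4 acyloxy group is the reverse of a 5-endo-trig closure and should be slow, because the ring C4–O1 bond lies close to the nodal plane of the exocyclic enolate.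

**Step 6**
Reactants: 14 (3R,4R)-3-(3,4,5-trimethoxybenzyl)-4-(3,4,5-trimethoxybenzoyl)dihydrofuran-2(3H)-one
Product: 16 (−)-cubebininolide, (3R,4R)-3,4-bis(3,4,5-trimethoxybenzyl)dihydrofuran-2(3H)-one, via benzylic alcohol 15 (not isolated)
Conditions: H2 (3 atm), 10% Pd/C, AcOH, HClO4 (cat.), rt
Reagents that add atoms: none
Why: Acid-promoted catalytic hydrogenolysis of an aryl ketone to the methylene passes through benzylic alcohol 15, whose protonated C–O bond is cleaved on the metal; the lactone, the methyl ethers and C2 are untouched, and any acid-induced enolisation at C3 should only return the favoured trans arrangement.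

**Compound list**

1 | 3-(3,4,5-trimethoxyphenyl)propanoic acid | COc1cc(CCC(=O)O)cc(OC)c1OC | starting material
2 | (S)-4-benzyl-2-oxazolidinone | O=C1OC[C@H](Cc2ccccc2)N1 | starting material
3 | 3-(3,4,5-trimethoxyphenyl)propanoic pivalic anhydride | COc1cc(CCC(=O)OC(=O)C(C)(C)C)cc(OC)c1OC | intermediate (not isolated)
4 | (S)-4-benzyl-3-[3-(3,4,5-trimethoxyphenyl)propanoyl]oxazolidin-2-one | COc1cc(CCC(=O)N2[C@@H](Cc3ccccc3)COC2=O)cc(OC)c1OC | intermediate
5 | 3',4',5'-trimethoxyacetophenone | CC(=O)c1cc(OC)c(OC)c(OC)c1 | starting material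
6 | 2-bromo-1-(3,4,5-trimethoxyphenyl)ethan-1-one | COc1cc(C(=O)CBr)cc(OC)c1OC | intermediate
7 | sodium (Z)-enolate of 4 | COc1cc(C/C=C(\[O-])N2[C@@H](Cc3ccccc3)COC2=O)cc(OC)c1OC.[Na+] | intermediate (not isolated)
8 | (S)-4-benzyl-3-[(R)-2-(3,4,5-trimethoxybenzyl)-4-oxo-4-(3,4,5-trimethoxyphenyl)butanoyl]oxazolidin-2-one | COc1cc(C[C@H](CC(=O)c2cc(OC)c(OC)c(OC)c2)C(=O)N2[C@@H](Cc3ccccc3)COC2=O)cc(OC)c1OC | intermediate
9 | (R)-2-(3,4,5-trimethoxybenzyl)-4-oxo-4-(3,4,5-trimethoxyphenyl)butaneperoxoic acid | COc1cc(C[C@H](CC(=O)c2cc(OC)c(OC)c(OC)c2)C(=O)OO)cc(OC)c1OC | intermediate (not isolated)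
10 | (R)-2-(3,4,5-trimethoxybenzyl)-4-oxo-4-(3,4,5-trimethoxyphenyl)butanoic acid | COc1cc(C[C@H](CC(=O)c2cc(OC)c(OC)c(OC)c2)C(=O)O)cc(OC)c1OC | intermediate
11 | formaldehyde | C=O | starting material
12 | (2R,3RS)-3-(hydroxymethyl)-4-oxo-2-(3,4,5-trimethoxybenzyl)-4-(3,4,5-trimethoxyphenyl)butanoic acid (C3 epimers; sodium salt in the flask) | COc1cc(C[C@H](C(CO)C(=O)c2cc(OC)c(OC)c(OC)c2)C(=O)O)cc(OC)c1OC | intermediate (not isolated)
13 | (3R,4RS)-3-(3,4,5-trimethoxybenzyl)-4-(3,4,5-trimethoxybenzoyl)dihydrofuran-2(3H)-one (mixture of epimers at position 4) | COc1cc(C(=O)C2COC(=O)[C@@H]2Cc2cc(OC)c(OC)c(OC)c2)cc(OC)c1OC | intermediate (not isolated)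
14 | (3R,4R)-3-(3,4,5-trimethoxybenzyl)-4-(3,4,5-trimethoxybenzoyl)dihydrofuran-2(3H)-one | COc1cc(C(=O)[C@H]2COC(=O)[C@@H]2Cc2cc(OC)c(OC)c(OC)c2)cc(OC)c1OC | intermediate
15 | (3R,4R)-4-[hydroxy(3,4,5-trimethoxyphenyl)methyl]-3-(3,4,5-trimethoxybenzyl)dihydrofuran-2(3H)-one (carbinol epimers) | COc1cc(C(O)[C@H]2COC(=O)[C@@H]2Cc2cc(OC)c(OC)c(OC)c2)cc(OC)c1OC | intermediate (not isolated)
16 | (−)-cubebininolide, (3R,4R)-3,4-bis(3,4,5-trimethoxybenzyl)dihydrofuran-2(3H)-one | COc1cc(C[C@H]2COC(=O)[C@@H]2Cc2cc(OC)c(OC)c(OC)c2)cc(OC)c1OC | target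

**Step count**

Total: 6 steps. Longest linear sequence: 5 steps (steps 1, 3, 4, 5, 6); step 2 is a one-step branch.

**Steps most likely to fail**

Step 5. Several things may go wrong in aqueous base: a second formaldehyde may add at C3, the aldol may lose water to an α-methylene ketone, or the adduct may revert by retro-aldol before lactonisation. The fallback moves the aldol to neutral Lewis-acid conditions, where a silyl enol ether can react only once. It sets out from 10. Esterification (MeI, K2CO3, DMF) should give methyl (R)-2-(3,4,5-trimethoxybenzyl)-4-oxo-4-(3,4,5-trimethoxyphenyl)butanoate F1. Soft enolisation of the ketone alone (TMSOTf, Et3N, CH2Cl2, 0 °C) should give methyl (R,Z)-2-(3,4,5-trimethoxybenzyl)-4-(3,4,5-trimethoxyphenyl)-4-(trimethylsilyloxy)but-3-enoate F2. A Mukaiyama aldol with aqueous formaldehyde (Yb(OTf)3 cat., THF/H2O, rt) should give methyl (2R,3RS)-3-(hydroxymethyl)-4-oxo-2-(3,4,5-trimethoxybenzyl)-4-(3,4,5-trimethoxyphenyl)butanoate F3. Acid lactonisation (p-TsOH, toluene, 60 °C) with loss of methanol brings the material back to the route at 13, which is equilibrated with DBU to 14 as in step 5.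

Step 3. The acidic α-bromoketone may quench the imide enolate by proton transfer, or the enolate may add to the ketone carbonyl in place of displacing bromide. The fallback installs the aryl ketone by acylating an aryl Grignard reagent and sets out from 4. The sodium enolate (NaN(SiMe3)2, THF, −78 °C) is alkylated with 2-bromo-N-methoxy-N-methylacetamide, which should give (S)-4-benzyl-3-[(R)-4-[methoxy(methyl)amino]-4-oxo-2-(3,4,5-trimethoxybenzyl)butanoyl]oxazolidin-2-one F4 with the same facial control. Cleavage with LiOH/H2O2 should give (R)-4-[methoxy(methyl)amino]-4-oxo-2-(3,4,5-trimethoxybenzyl)butanoic acid F5. Addition of 3,4,5-trimethoxyphenylmagnesium bromide (3 equiv, THF, 0 °C) to the Weinreb amide of the carboxylate salt brings the material back at 10.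

Step 6. The reduction may stall at the benzylic alcohol stage, where acyl migration from O1 to the benzylic oxygen competes, because the 3,4,5-trimethoxyphenyl ring supports benzylic cation character only moderately. The fallback removes the carbonyl oxygen by desulfurisation and sets out from 14. Thioketalisation (ethane-1,2-dithiol, BF3·OEt2, CH2Cl2, rt) should give (3R,4R)-3-(3,4,5-trimethoxybenzyl)-4-[2-(3,4,5-trimethoxyphenyl)-1,3-dithiolan-2-yl]dihydrofuran-2(3H)-one F6. Raney Ni in refluxing EtOH then cleaves both C–S bonds and arrives at the target 16.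

**Further compounds**

F1 | step 5 | methyl (R)-2-(3,4,5-trimethoxybenzyl)-4-oxo-4-(3,4,5-trimethoxyphenyl)butanoate | COc1cc(C[C@H](CC(=O)c2cc(OC)c(OC)c(OC)c2)C(=O)OC)cc(OC)c1OC
F2 | step 5 | methyl (R,Z)-2-(3,4,5-trimethoxybenzyl)-4-(3,4,5-trimethoxyphenyl)-4-(trimethylsilyloxy)but-3-enoate | COc1cc(C[C@H](/C=C(\O[Si](C)(C)C)c2cc(OC)c(OC)c(OC)c2)C(=O)OC)cc(OC)c1OC
F3 | step 5 | methyl (2R,3RS)-3-(hydroxymethyl)-4-oxo-2-(3,4,5-trimethoxybenzyl)-4-(3,4,5-trimethoxyphenyl)butanoate | COc1cc(C[C@H](C(CO)C(=O)c2cc(OC)c(OC)c(OC)c2)C(=O)OC)cc(OC)c1OC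
F4 | step 3 | (S)-4-benzyl-3-[(R)-4-[methoxy(methyl)amino]-4-oxo-2-(3,4,5-trimethoxybenzyl)butanoyl]oxazolidin-2-one | COc1cc(C[C@H](CC(=O)N(C)OC)C(=O)N2[C@@H](Cc3ccccc3)COC2=O)cc(OC)c1OC
F5 | step 3 | (R)-4-[methoxy(methyl)amino]-4-oxo-2-(3,4,5-trimethoxybenzyl)butanoic acid | COc1cc(C[C@H](CC(=O)N(C)OC)C(=O)O)cc(OC)c1OC
F6 | step 6 | (3R,4R)-3-(3,4,5-trimethoxybenzyl)-4-[2-(3,4,5-trimethoxyphenyl)-1,3-dithiolan-2-yl]dihydrofuran-2(3H)-one | COc1cc(C2(SCCS2)[C@H]2COC(=O)[C@@H]2Cc2cc(OC)c(OC)c(OC)c2)cc(OC)c1OC
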